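Take the fraction of Ja left and the fraction of Jb left, both counted on the Ja charge, and ask which of them the loss of Ja answers to.

the same everywhere: Ja 0.50 M
- Sunday's: Jb 0.95 equiv; Jc 0.15 M; the very flask that is asked about, followed so far
- Thursday's: Jb 0.95 equiv; Jc 0.075 M; run made earlier
- flask: Jb 0.950 equiv; Jc 0.150 M; time 20 h

- Sunday's (time / h: Ja / %, Jd / %): 1.33: 91.6, 7.1; 2.50: 86.3, 11.4; 4.00: 81.5, 14.4; 5.00: 78.2, 14.3; 6.00: 74.7, 16.3; 8.00: 69.4, 17.4
- Thursday's (time / h: Ja / %, Jd / %): 1.00: 95.9, 5.7; 2.00: 90.4, 9.8; 3.00: 85.2, 12.8; 5.00: 77.1, 18.3; 8.00: 69.4, 19.3; 15.0: 55.2, 17.4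

(scatter of a reading: 1 percentage point)

1. amount of Ja at 20 h, in percent of the Ja charged
2. amount of Jd at 20 h, in percent of the Ja charged
3. amount of Je at 20 h, in percent of the Ja charged

**Two near twins.** Sunday's flask carries twice the Jc of Thursday's, yet both read Ja 69.4% at 8.00 h, while Jd reads 17.4% on Sunday and 19.3% on Thursday, a difference not far above the scatter of 1 percentage point.

**Pair constant.** We treat the loss of Ja as second-order, and with Jb, the limiting reagent, falling one for one with Ja, so that it stays 0.0500 of the Ja charge below Ja, Sunday's reading at 8.00 h gives 0.0587 h⁻¹ for the pair constant, the fraction of Ja lost per hour divided by the fraction of Ja left times the fraction of Jb left. Thursday's reading at 15.0 h gives 0.0582 h⁻¹, and the two flasks stand at the same Ja because the constant read from them is the same with either charge of Jc.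

**The missing part.** Thursday's readings leave 27.4% unaccounted for at 15.0 h. If we book that gap as Je, taking two Jb each, the window from 8.00 h to 15.0 h reads 0.0858 h⁻¹, higher than the constant above, so we book the gap not to Je but to a product that carries one Jb, the one taken up with Ja, and takes no second one. For Sunday's flask at 20 h our constant then gives Ja 48.0%.

**The forecast.** It observes that “Doubling Jc lowers Jd and raises Je”, and gives Ja 49%, Jd 14% and Je 37%; on Je it differs from our reckoning.

**The result.** Sunday's flask gives Ja 47.6%, against our 48.0%, Jd 13.6% and Je 0.442%, and the rest of the Ja charge stands as Jg 35.7% and Jf 2.65%.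

    Ja + Jb → Jd (k = 0.120 M⁻¹ h⁻¹)
    Jb + Jd → Je (k = 0.00500 M⁻¹ h⁻¹)
    Jd → Jg (k = 0.120 h⁻¹)
    Jd + Jc → Jf (k = 0.0620 M⁻¹ h⁻¹)

**Less Jb.** In the neighbour flask, with Jb cut to 0.380 equiv and the other charges and the time held, Jb stays 0.620 of the Ja charge below Ja, and the same pair constant 0.0587 h⁻¹ puts Ja at 75.9%; that flask holds Ja 75.7%.

Readings and results are calculated with constants of no real substance; noise was put on by code.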